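**Plan**

- Cuts: the Si–O bond and the lactam C5=O go last. Lactone D (O–C11, C12–Cα) and the C10–ethyl bond lead back to a cross-conjugated dienone, and C1–OH to the para carbon of a 6-hydroxyindoline. The N4–C9a bond is cut by a 1,2-shift back to the C5–C9a bond of a peri-fused six-membered cyclic imine. C5–C9a (Friedel–Crafts), C8–C9 (Negishi) and C13–C14 (homoenolate addition) then lead to an iodotyrosine.
- Forward: lactone E is made first, then the tetralone ring, then the six-membered imine ring (N4, C5, C9a, C1, C2, C3). One photochemical 1,2-shift contracts this ring to ring B and expands the carbocycle to ring A. Dearomatisation gives ring C, lactone D is closed, and the lactam is reduced.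
- Enabling feature: N4 stands between C5 and the sp2 carbon C9a, and C1(OH)–C9a(N4)=C9–C10 is the oxidation pattern of a para-hydroxylated 6-hydroxyindoline. Ring C can therefore be carried as an arene whose carbon C9a migrates from C5 to N4.
- Stereochemistry: C3 from L-tyrosine; C15 from a chiral 3-hydroxy-2-methylpropanoate; C13 by chelation-controlled addition; C1 by water attack anti to the C3 substituent; C12 by Michael addition anti to the C1 silyloxy group; C10 and C11 by syn hydroboration anti to the C12 substituent, then SN2 inversion at C11; Cα of lactone D by protonation on the convex face.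

Key step: step 8

Assumption: the four starting materials are taken as purchasable. Locants used throughout: ring B = N4, C3, C2, C1, C9a; ring A = N4, C5–C9, C9a; ring C = C9a, C9, C10, C11, C12, C1; lactone E = C13 (on C3), C14, C15, C=O, O; Cα = methyl-bearing carbon of lactone D.

**Route**

Step 1
Reactants: 1 N-(tert-butoxycarbonyl)-3-iodo-L-tyrosine
Product: 2 methyl N-(tert-butoxycarbonyl)-3-iodo-O-methyl-L-tyrosinate
Conditions: MeI, K2CO3, DMF, rt
Reagents that add atoms: iodomethane, CI
Why: Base-mediated O-alkylation (Williamson ether synthesis and carboxylate esterification) should methylate the phenol and the acid in one operation while the carbamate N–H and the α-stereocentre stay untouched.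

Step 2
Reactants: 2 methyl N-(tert-butoxycarbonyl)-3-iodo-O-methyl-L-tyrosinate
Product: 3 tert-butyl N-[(2S)-1-(3-iodo-4-methoxyphenyl)-3-oxopropan-2-yl]carbamate
Conditions: iBu2AlH, toluene, −78 °C; aq. potassium sodium tartrate; used crude
Reagents that add atoms: none
Why: Partial ester reduction by iBu2AlH should stop at the aluminium hemiacetal at −78 °C and give the configurationally labile N-Boc α-amino aldehyde, which is used at once; the aryl iodide and carbamate are inert.

Step 3
Reactants: 4 methyl (S)-3-hydroxy-2-methylpropanoate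
Product: 5 methyl (R)-3-iodo-2-methylpropanoate
Conditions: I2, PPh3, imidazole, CH2Cl2, 0 °C → rt
Reagents that add atoms: iodine, II
Why: Appel iodination of the primary alcohol does not touch the stereocentre (the descriptor changes from S to R only because the priorities change).

Step 4
Reactants: 5 methyl (R)-3-iodo-2-methylpropanoate; 3 tert-butyl N-[(2S)-1-(3-iodo-4-methoxyphenyl)-3-oxopropan-2-yl]carbamate
Product: 9 tert-butyl N-[(1S)-2-(3-iodo-4-methoxyphenyl)-1-[(2S,4S)-4-methyl-5-oxooxolan-2-yl]ethyl]carbamate, via zinc homoenolate 6 (not isolated), via titanium homoenolate 7 (not isolated), via hydroxy ester 8 (not isolated)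
Conditions: 5, Zn–Cu couple, toluene/DMA, 60 °C; TiCl(OiPr)3, −20 °C; then 3, −20 → 0 °C; aq. NH4Cl; then AcOH (cat.), toluene, 80 °C
Reagents that add atoms: none
Why: Zinc insertion gives the ester homoenolate, which after transmetalation to titanium should add to the N-Boc α-amino aldehyde under chelation control (homoenolate aldehyde addition of the type used for hydroxyethylene isostere lactones), setting C13 syn to the C3 nitrogen; the γ-hydroxy ester then lactonises under acid, and C15 is carried in from 5.

Step 5
Reactants: 9 tert-butyl N-[(1S)-2-(3-iodo-4-methoxyphenyl)-1-[(2S,4S)-4-methyl-5-oxooxolan-2-yl]ethyl]carbamate; 10 tert-butyl 4-bromobutanoate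
Product: 12 tert-butyl 4-[5-[(2S)-2-[(tert-butoxycarbonyl)amino]-2-[(2S,4S)-4-methyl-5-oxooxolan-2-yl]ethyl]-2-methoxyphenyl]butanoate, via alkylzinc bromide 11 (not isolated)
Conditions: 10, Zn dust, LiCl, THF, 40 °C; then 9, Pd2(dba)3 (2.5 mol%), SPhos (10 mol%), THF, 50 °C
Reagents that add atoms: none
Why: Negishi coupling of a primary alkylzinc reagent with the aryl iodide under zerovalent palladium and a bulky biarylphosphine should join C8 to C9 and tolerates the lactone, the ester and the carbamate N–H.

Step 6
Reactants: 12 tert-butyl 4-[5-[(2S)-2-[(tert-butoxycarbonyl)amino]-2-[(2S,4S)-4-methyl-5-oxooxolan-2-yl]ethyl]-2-methoxyphenyl]butanoate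
Product: 15 tricyclic imine (N4=C5 inside the six-membered ring N4–C5–C9a–C1–C2–C3; 10-methoxy arene; lactone E on C3), via amino acid 13 (not isolated), via amino tetralone 14 (not isolated)
Conditions: CF3CO2H, CH2Cl2, rt; concentrate; CF3SO3H, ClCH2CH2Cl, 60 °C; aq. K2CO3; then 4 Å molecular sieves, toluene, 60 °C
Reagents that add atoms: none
Why: Acid removes the Boc group and the tert-butyl ester, the acylium ion of the free acid should close the six-membered ketone ring on C9a, the only free position ortho to the chain (intramolecular Friedel–Crafts acylation), and the liberated amine condenses with the peri ketone to the six-membered cyclic imine.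

Step 7
Reactants: 15 tricyclic imine
Product: 16 oxaziridine of 15 (O bridging N4 and C5; mixture of diastereomers at the three-membered ring)
Conditions: mCPBA, NaHCO3, CH2Cl2, 0 °C
Reagents that add atoms: 3-chloroperoxybenzoic acid, OOC(=O)c1cccc(Cl)c1
Why: Peracid oxidation of an imine to the oxaziridine (standard oxaziridine synthesis) should outrun any attack on the anisole ring; the diastereomer mixture is used as such because both new centres are lost in step 8.

Step 8
Reactants: 16 oxaziridine of 15
Product: 17 tricyclic lactam (N-acyl indoline: ring B N4–C3–C2–C1–C9a, ring A N4–C5(=O)–C6–C7–C8–C9–C9a, aromatic ring C with 10-OMe, lactone E on C3)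
Conditions: hν (254 nm, quartz), MeCN, rt
Reagents that add atoms: none
Why: Excitation of the oxaziridine breaks the weak N–O bond and, as the C5 carbonyl forms, the C5–C9a bond lying anti to the nitrogen lone pair shifts to N4 (1,2-aryl shift from carbon to nitrogen), giving the N-acyl indoline. The closest known reaction type is the photochemical oxaziridine-to-amide rearrangement, which contracts the ring of oxaziridines fused to cyclic imines or nitrones and expands spiro-oxaziridines to lactams. No ring is closed by cyclisation: ring B arises by contraction of the six-membered ring N4, C5, C9a, C1, C2, C3 with expulsion of C5, and ring A arises by one-atom expansion of the tetralone-derived carbocycle as N4 is inserted between C5 and C9a. No new stereocentre is formed, C3, C13 and C15 are not involved, and the two oxaziridine centres disappear, so both diastereomers of 16 should converge. The step needs migration of aryl carbon C9a and not of C6: the ring fusion holds C9a cis to C3 across the oxaziridine and hence anti to the nitrogen lone pair, and a shift of C6 would give a strained amide with nitrogen at a bridgehead. The arene carbon is also a good migrating group because it can bridge to nitrogen through its π-system.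

Step 9
Reactants: 17 tricyclic lactam
Product: 18 phenol (10-OH) of 17
Conditions: BBr3, CH2Cl2, −78 → 0 °C; then H2O
Reagents that add atoms: none
Why: Lewis-acid cleavage of the aryl methyl ether by BBr3 at low temperature should leave the lactone and the lactam intact.

Step 10
Reactants: 18 phenol
Product: 19 (1S,3S)-1-hydroxy dienone (C10=O, C11=C12, C9=C9a enamide, lactam C5=O)
Conditions: PhI(OAc)2, MeCN/H2O (3:1), 0 °C
Reagents that add atoms: water, O
Why: In this oxidative dearomatisation with a hypervalent iodine reagent the phenoxenium ion should be captured by water at the alkyl-substituted para carbon C1 on the face opposite the C3 substituent, which A(1,3) strain with the lactam carbonyl holds pseudo-axial, so C1–OH comes out trans to the lactone E side chain.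

Step 11
Reactants: 19 1-hydroxy dienone
Product: 20 1-O-triethylsilyl ether of 19
Conditions: Et3SiOTf, 2,6-lutidine, CH2Cl2, −78 → 0 °C
Reagents that add atoms: triethylsilyl trifluoromethanesulfonate, CC[Si](CC)(CC)OS(=O)(=O)C(F)(F)F
Why: A silyl triflate with a hindered base should silylate the tertiary alcohol, which blocks hydroxyl-directed syn addition in step 12 and protects the alcohol to the end; the buffer prevents a dienone–phenol rearrangement.

Step 12
Reactants: 20 silyl ether; 21 dibenzyl malonate
Product: 23 C10 ketone carrying C(CH3)(CO2Bn)2 on C12 (anti to the C1 silyloxy group), via Michael adduct 22 (not isolated)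
Conditions: 21, NaH, THF, 0 °C → rt; then MeI, rt
Reagents that add atoms: iodomethane, CI
Why: Michael addition of the malonate anion should occur at C12 of the disubstituted enone, anti to the bulky silyloxy group on C1, which sets C12; the tetrasubstituted nitrogen-bearing C9=C9a bond is a vinylogous imide and does not accept, and the resulting malonate anion is C-methylated in the same flask.

Step 13
Reactants: 23 methylmalonate ketone
Product: 24 dienyl triflate (C10(OTf)=C11, C9=C9a)
Conditions: KN(SiMe3)2, THF, −78 °C; then PhNTf2, −78 → 0 °C; basic work-up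
Reagents that add atoms: N-phenylbis(trifluoromethanesulfonimide), FC(F)(F)S(=O)(=O)N(c1ccccc1)S(=O)(=O)C(F)(F)F
Why: Kinetic deprotonation at C11, the only enolisable position of the C10 ketone and more acidic than the lactone and lactam α-positions, followed by O-triflation should turn the former phenol oxygen into a leaving group; acid is avoided because the silyloxy diene could aromatise by loss of silanol.

Step 14
Reactants: 24 dienyl triflate
Product: 25 10-ethyl diene (C10(Et)=C11, C9=C9a)
Conditions: EtMgBr, Fe(acac)3 (5 mol%), THF/NMP, −30 °C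
Reagents that add atoms: ethylmagnesium bromide, CC[Mg]Br
Why: Iron-catalysed Kumada-type cross-coupling of the dienyl triflate with the alkyl Grignard reagent is fast at −30 °C, so the esters, lactone and lactam should survive and β-hydride loss from the ethyl group is not a problem.

Step 15
Reactants: 25 10-ethyl diene
Product: 26 C11 alcohol (10-H and 11-OH both anti to the C12 substituent; ethyl cis to it)
Conditions: BH3·SMe2, THF, 0 °C → rt; then 30% H2O2, aq. NaOAc, 0 °C
Reagents that add atoms: hydrogen peroxide, OO
Why: In this hydroboration–oxidation boron should go to the less substituted diene terminus C11 and hydrogen to C10, syn and on the face opposite the quaternary carbon on C12, which sets C10 and gives the C11 alcohol trans to the C12 substituent; the tetrasubstituted enamide C9=C9a is inert.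

Step 16
Reactants: 26 C11 alcohol
Product: 27 C11 methanesulfonate
Conditions: MsCl, Et3N, CH2Cl2, 0 °C
Reagents that add atoms: methanesulfonyl chloride, CS(Cl)(=O)=O
Why: Sulfonylation of the secondary alcohol should turn C11–O into a leaving group with retention.

Step 17
Reactants: 27 C11 methanesulfonate
Product: 30 silyl-protected lactam carrying cis-fused lactone D (O on C11; methyl on the concave face), via malonic diacid 28 (not isolated), via lactone acid 29 (not isolated)
Conditions: H2 (1 atm), Pd/C, EtOAc, rt; filter; NaHCO3 (1 equiv), DMF, 50 °C; then 110 °C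
Reagents that add atoms: none
Why: Hydrogenolysis frees the malonic acid, one carboxylate should displace the C11 mesylate from the rear (SN2, 5-exo-tet) to give the cis-fused γ-lactone with inversion at C11, and the remaining carboxyl is lost thermally with protonation of the enol on the convex face (opposite C1), which places the methyl group on the concave face as required.

Step 18
Reactants: 30 lactam with lactone D
Product: 31 thiolactam (C5=S)
Conditions: Lawesson's reagent, toluene, 80 °C
Reagents that add atoms: Lawesson's reagent, COc1ccc(cc1)P1(=S)SP(=S)(S1)c1ccc(OC)cc1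
Why: Thionation with Lawesson's reagent should be selective for the tertiary lactam, because amides react far faster than the two lactones.

Step 19
Reactants: 31 thiolactam
Product: 32 1-O-triethylsilyl ether of the target
Conditions: Raney nickel, EtOH, rt
Reagents that add atoms: none
Why: Reductive desulfurisation of the thiolactam with Raney nickel should give the C5 methylene group, turning the enamide into the enamine N4–C9a=C9; the tetrasubstituted double bond and the lactones should not be reduced under these mild conditions.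

Step 20
Reactants: 32 silyl ether of the target
Product: 33 target (CNP0179500.1)
Conditions: Bu4NF, AcOH, THF, 0 °C → rt
Reagents that add atoms: none
Why: Fluoride should cleave the tertiary silyl ether, and buffering with acetic acid protects the two lactones and the enamine from base-induced epimerisation or opening.

**Compound list**

1 | N-(tert-butoxycarbonyl)-3-iodo-L-tyrosine | CC(C)(C)OC(=O)N[C@@H](Cc1ccc(O)c(I)c1)C(=O)O | starting material
2 | methyl N-(tert-butoxycarbonyl)-3-iodo-O-methyl-L-tyrosinate | CC(C)(C)OC(=O)N[C@@H](Cc1ccc(OC)c(I)c1)C(=O)OC | intermediate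
3 | tert-butyl N-[(2S)-1-(3-iodo-4-methoxyphenyl)-3-oxopropan-2-yl]carbamate | CC(C)(C)OC(=O)N[C@@H](Cc1ccc(OC)c(I)c1)C=O | intermediate
4 | methyl (S)-3-hydroxy-2-methylpropanoate | COC(=O)[C@@H](C)CO | starting material
5 | methyl (R)-3-iodo-2-methylpropanoate | COC(=O)[C@@H](C)CI | intermediate
6 | [(2R)-3-methoxy-2-methyl-3-oxopropyl]zinc iodide (zinc homoenolate) | COC(=O)[C@@H](C)C[Zn]I | intermediate
7 | [(2R)-3-methoxy-2-methyl-3-oxopropyl]titanium triisopropoxide (titanium homoenolate) | COC(=O)[C@@H](C)C[Ti](OC(C)C)(OC(C)C)OC(C)C | intermediate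
8 | methyl (2S,4S,5S)-5-[(tert-butoxycarbonyl)amino]-4-hydroxy-6-(3-iodo-4-methoxyphenyl)-2-methylhexanoate | COC(=O)[C@@H](C)C[C@H](O)[C@H](Cc1ccc(OC)c(I)c1)NC(=O)OC(C)(C)C | intermediate
9 | tert-butyl N-[(1S)-2-(3-iodo-4-methoxyphenyl)-1-[(2S,4S)-4-methyl-5-oxooxolan-2-yl]ethyl]carbamate | CC(C)(C)OC(=O)N[C@H]([C@@H]1C[C@H](C)C(=O)O1)Cc1ccc(OC)c(I)c1 | intermediate
10 | tert-butyl 4-bromobutanoate | CC(C)(C)OC(=O)CCCBr | starting material
11 | (4-tert-butoxy-4-oxobutyl)zinc bromide | CC(C)(C)OC(=O)CCC[Zn]Br | intermediate
12 | tert-butyl 4-[5-[(2S)-2-[(tert-butoxycarbonyl)amino]-2-[(2S,4S)-4-methyl-5-oxooxolan-2-yl]ethyl]-2-methoxyphenyl]butanoate | CC(C)(C)OC(=O)N[C@H]([C@@H]1C[C@H](C)C(=O)O1)Cc1ccc(OC)c(CCCC(=O)OC(C)(C)C)c1 | intermediate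
13 | 4-[5-[(2S)-2-amino-2-[(2S,4S)-4-methyl-5-oxooxolan-2-yl]ethyl]-2-methoxyphenyl]butanoic acid | N[C@H]([C@@H]1C[C@H](C)C(=O)O1)Cc1ccc(OC)c(CCCC(=O)O)c1 | intermediate
14 | 8-[(2S)-2-amino-2-[(2S,4S)-4-methyl-5-oxooxolan-2-yl]ethyl]-5-methoxy-3,4-dihydronaphthalen-1(2H)-one | N[C@H]([C@@H]1C[C@H](C)C(=O)O1)Cc1ccc(OC)c2CCCC(=O)c12 | intermediate
15 | tricyclic imine: N4=C5 in the six-membered ring N4–C5–C9a–C1–C2–C3, peri-fused to the 10-methoxy arene and the C5–C9 carbocycle; (3S), lactone E (13S,15S) | COc1ccc2C[C@@H]([C@@H]3C[C@H](C)C(=O)O3)N=C3CCCc1c23 | intermediate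
16 | oxaziridine of 15 (O bridging N4 and C5; both diastereomers at N4/C5) | COc1ccc2C[C@@H]([C@@H]3C[C@H](C)C(=O)O3)N3OC34CCCc1c24 | intermediate
17 | tricyclic lactam: (3S)-N-acyl indoline with fused azepinone (N4–C9a bond, C5=O), 10-OMe, lactone E on C3 | COc1ccc2C[C@@H]([C@@H]3C[C@H](C)C(=O)O3)N3C(=O)CCCc1c23 | intermediate
18 | phenol: 10-OH analogue of 17 | Oc1ccc2C[C@@H]([C@@H]3C[C@H](C)C(=O)O3)N3C(=O)CCCc1c23 | intermediate
19 | (1S,3S)-1-hydroxy dienone: C10=O, C11=C12, C9=C9a, lactam C5=O; 1-OH trans to the C3 side chain | O=C1C2=C3N(C(=O)CCC2)[C@H]([C@@H]2C[C@H](C)C(=O)O2)C[C@]3(O)C=C1 | intermediate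
20 | 1-O-triethylsilyl ether of 19 | O=C1C2=C3N(C(=O)CCC2)[C@H]([C@@H]2C[C@H](C)C(=O)O2)C[C@]3(O[Si](CC)(CC)CC)C=C1 | intermediate
21 | dibenzyl malonate | O=C(CC(=O)OCc1ccccc1)OCc1ccccc1 | starting material
22 | Michael adduct: CH(CO2Bn)2 on C12 anti to 1-OSiEt3, C10 ketone (present as its sodium malonate enolate) | O=C1C2=C3N(C(=O)CCC2)[C@H]([C@@H]2C[C@H](C)C(=O)O2)C[C@]3(O[Si](CC)(CC)CC)[C@H](C(C(=O)OCc2ccccc2)C(=O)OCc2ccccc2)C1 | intermediate
23 | methylmalonate ketone: C(CH3)(CO2Bn)2 on C12, C10 ketone | O=C1C2=C3N(C(=O)CCC2)[C@H]([C@@H]2C[C@H](C)C(=O)O2)C[C@]3(O[Si](CC)(CC)CC)[C@H](C(C)(C(=O)OCc2ccccc2)C(=O)OCc2ccccc2)C1 | intermediate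
24 | dienyl triflate: C10(OTf)=C11, C9=C9a | C1=C(OS(=O)(=O)C(F)(F)F)C2=C3N(C(=O)CCC2)[C@H]([C@@H]2C[C@H](C)C(=O)O2)C[C@]3(O[Si](CC)(CC)CC)[C@@H]1C(C)(C(=O)OCc1ccccc1)C(=O)OCc1ccccc1 | intermediate
25 | 10-ethyl diene: C10(Et)=C11, C9=C9a | C1=C(CC)C2=C3N(C(=O)CCC2)[C@H]([C@@H]2C[C@H](C)C(=O)O2)C[C@]3(O[Si](CC)(CC)CC)[C@@H]1C(C)(C(=O)OCc1ccccc1)C(=O)OCc1ccccc1 | intermediate
26 | C11 alcohol: 10-ethyl cis and 11-OH trans to the C12 substituent | CC[C@@H]1C2=C3N(C(=O)CCC2)[C@H]([C@@H]2C[C@H](C)C(=O)O2)C[C@]3(O[Si](CC)(CC)CC)[C@H](C(C)(C(=O)OCc2ccccc2)C(=O)OCc2ccccc2)[C@H]1O | intermediate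
27 | C11 methanesulfonate of 26 | CC[C@@H]1C2=C3N(C(=O)CCC2)[C@H]([C@@H]2C[C@H](C)C(=O)O2)C[C@]3(O[Si](CC)(CC)CC)[C@H](C(C)(C(=O)OCc2ccccc2)C(=O)OCc2ccccc2)[C@H]1OS(C)(=O)=O | intermediate
28 | malonic diacid of 27 | CC[C@@H]1C2=C3N(C(=O)CCC2)[C@H]([C@@H]2C[C@H](C)C(=O)O2)C[C@]3(O[Si](CC)(CC)CC)[C@H](C(C)(C(=O)O)C(=O)O)[C@H]1OS(C)(=O)=O | intermediate
29 | lactone acid: cis-fused lactone D with α-methyl and α-carboxyl (both epimers at Cα) | CC[C@@H]1C2=C3N(C(=O)CCC2)[C@H]([C@@H]2C[C@H](C)C(=O)O2)C[C@]3(O[Si](CC)(CC)CC)[C@H]2[C@@H]1OC(=O)C2(C)C(=O)O | intermediate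
30 | 1-O-triethylsilyl 5-oxo derivative of the target (lactam with lactones D and E) | CC[C@@H]1C2=C3N(C(=O)CCC2)[C@H]([C@@H]2C[C@H](C)C(=O)O2)C[C@]3(O[Si](CC)(CC)CC)[C@H]2[C@@H]1OC(=O)[C@H]2C | intermediate
31 | thiolactam (C5=S) of 30 | CC[C@@H]1C2=C3N(C(=S)CCC2)[C@H]([C@@H]2C[C@H](C)C(=O)O2)C[C@]3(O[Si](CC)(CC)CC)[C@H]2[C@@H]1OC(=O)[C@H]2C | intermediate
32 | 1-O-triethylsilyl ether of the target | CC[C@@H]1C2=C3N(CCCC2)[C@H]([C@@H]2C[C@H](C)C(=O)O2)C[C@]3(O[Si](CC)(CC)CC)[C@H]2[C@@H]1OC(=O)[C@H]2C | intermediate
33 | target CNP0179500.1 | CC[C@@H]1C2=C3N(CCCC2)[C@H]([C@@H]2C[C@H](C)C(=O)O2)C[C@]3(O)[C@H]2[C@@H]1OC(=O)[C@H]2C | target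

**Step count and risks**

Total steps: 20. Longest linear sequence: 19 steps (1 to 33 through steps 1, 2 and 4–20); step 3 is a one-step side branch.

Steps most likely to fail:

Step 8. Under irradiation the oxaziridine may revert to nitrone or imine, or fragment unselectively, instead of undergoing the aryl shift. Fallback (intramolecular Schmidt reaction): the amino acid 13, isolated as its salt after the CF3CO2H stage of step 6, is treated with imidazole-1-sulfonyl azide hydrogen sulfate (CuSO4 cat., K2CO3, MeOH) to give the azido acid F1. CF3SO3H in ClCH2CH2Cl then closes the ketone ring to the azido tetralone F2, which in the same acid should add the azide to the ketone and shift aryl carbon C9a to nitrogen with loss of nitrogen gas. This gives 17, where the route is rejoined.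

Step 10. The phenoxenium ion may be captured with poor facial selectivity, or at the ortho carbon. Fallback (concerted oxygen transfer instead of ionic capture): photo-oxygenation of the phenolate of 18 (O2, rose bengal, visible light, K2CO3, MeCN/H2O) should add singlet oxygen across C1 and C10 on the face opposite the C3 substituent. This gives the C1 hydroperoxide F3, which Me2S reduces to 19.

Step 15. Borane may reduce the lactam carbonyl competitively, or add on the face syn to the C12 substituent. Fallback from 23, which keeps the C10 ketone and builds lactone D first: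
- PhNMe3Br3 (THF, 0 °C) should brominate C11 anti to the C12 substituent to give the bromo ketone F4.
- Heating (MeCN, 80 °C) lets a benzyl ester carbonyl displace bromide with inversion and lose benzyl bromide, giving the cis-fused lactone benzyl ester F5.
- Hydrogenolysis (H2, Pd/C, EtOAc) and heating to 110 °C give the keto lactone F6.
- Wittig olefination with Ph3P=CHCH3 (THF) gives the ethylidene compound F7.
- Hydrogenation (H2, Pd/C) on the face opposite lactone D should give 30.

Further compounds
F1 | step 8 | 4-[5-[(2S)-2-azido-2-[(2S,4S)-4-methyl-5-oxooxolan-2-yl]ethyl]-2-methoxyphenyl]butanoic acid | [N-]=[N+]=N[C@H]([C@@H]1C[C@H](C)C(=O)O1)Cc1ccc(OC)c(CCCC(=O)O)c1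
F2 | step 8 | 8-[(2S)-2-azido-2-[(2S,4S)-4-methyl-5-oxooxolan-2-yl]ethyl]-5-methoxy-3,4-dihydronaphthalen-1(2H)-one | [N-]=[N+]=N[C@H]([C@@H]1C[C@H](C)C(=O)O1)Cc1ccc(OC)c2CCCC(=O)c12
F3 | step 10 | C1 hydroperoxide corresponding to 19 | O=C1C2=C3N(C(=O)CCC2)[C@H]([C@@H]2C[C@H](C)C(=O)O2)C[C@]3(OO)C=C1
F4 | step 15 | C11 bromo ketone of 23 (bromine anti to the C12 substituent) | O=C1C2=C3N(C(=O)CCC2)[C@H]([C@@H]2C[C@H](C)C(=O)O2)C[C@]3(O[Si](CC)(CC)CC)[C@H](C(C)(C(=O)OCc2ccccc2)C(=O)OCc2ccccc2)[C@H]1Br
F5 | step 15 | C10 ketone with cis-fused lactone D bearing α-methyl and α-benzyloxycarbonyl (both epimers at Cα) | O=C1C2=C3N(C(=O)CCC2)[C@H]([C@@H]2C[C@H](C)C(=O)O2)C[C@]3(O[Si](CC)(CC)CC)[C@H]2[C@@H]1OC(=O)C2(C)C(=O)OCc1ccccc1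
F6 | step 15 | C10 ketone with lactone D (methyl on the concave face) | O=C1C2=C3N(C(=O)CCC2)[C@H]([C@@H]2C[C@H](C)C(=O)O2)C[C@]3(O[Si](CC)(CC)CC)[C@H]2[C@@H]1OC(=O)[C@H]2C
F7 | step 15 | C10 ethylidene compound (mixture of alkene isomers) | CC=C1C2=C3N(C(=O)CCC2)[C@H]([C@@H]2C[C@H](C)C(=O)O2)C[C@]3(O[Si](CC)(CC)CC)[C@H]2[C@@H]1OC(=O)[C@H]2C
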